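**Side tally.** Reckon side product as a running sum over the target curve, and the asked share, target over target plus side product, follows from that sum and the end target.

| flask | starting material | partner | second substrate | remark | time |
|---|---|---|---|---|---|
| west | 0.023 M | 0.50 equiv | 5 equiv | run made earlier |  |
| north-east | 0.023 M | 0.50 equiv | 2.5 equiv | run made earlier |  |
| south-west | 0.023 M | 0.50 equiv | 3.8 equiv | run made earlier |  |
| north-west | 0.023 M | 0.25 equiv | 5 equiv | run made earlier |  |
| violet | 0.023 M (fed, over 6.0 min) | 0.500 equiv | 5.00 equiv | all else is in the flask from the start; the feed brings no volume worth counting | 8.0 min |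
| ochre | 0.023 M (fed, over 40 s) | 0.500 equiv | 5.00 equiv | all else is in the flask from the start; the feed brings no volume worth counting | 8.0 min |
| amber | 0.023 M | 0.500 equiv (fed, over 6.0 min) | 5.00 equiv | all else is in the flask from the start; the feed brings no volume worth counting | 8.0 min |
| teal | 0.023 M | 0.500 equiv | 5.00 equiv | everything together at the start | 8.0 min |

- west (time / min: target / %, side product / %): 0.833: 12.7, 0; 1.50: 11.2, 0.4; 2.50: 7.5, 0.4; 3.00: 6.1, 0.3; 4.00: 6.7, 1.8; 5.00: 5.4, 0.4
- north-east (time / min: target / %, side product / %): 0.417: 14.5, 0.8; 0.667: 12.9, 2.1; 1.00: 14.7, 0; 2.00: 12.4, 1.8; 3.00: 11.6, 1.2; 5.00: 10.1, 2.1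
- south-west (time / min: target / %, side product / %): 0.833: 13.0, 1.4; 1.50: 12.1, 0; 2.50: 9.1, 0.9; 3.00: 10.6, 2.6; 4.00: 6.1, 0.1; 5.00: 6.4, 3.4
- north-west (time / min: target / %, side product / %): 0.417: 5.8, 0; 1.33: 5.8, 1.2; 2.00: 4.8, 2.5; 3.00: 5.6, 0.2; 5.00: 1.7, 2.0

(each reading ± 1 percentage point)

- the flask that comes out highest in share of target in target plus side product, or "all alike" when all lie within 1.5 percentage points (violet / ochre / amber / teal / all alike)
- share of target in target plus side product at the end, violet
- share of target in target plus side product at the end, ochre
- share of target in target plus side product at the end, amber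
- share of target in target plus side product at the end, teal

- percent here means starting material units held: one side product counts as two
- reactions considered so far: starting material + target -> side product; starting material + partner <-> target; second substrate <-> dormant form; second substrate + partner <-> second product

Pooling the last side readings of the earlier runs over the areas under their target curves gives 0.0454 min⁻¹ for the side-tally rate, the fraction of the charge gained as side product per minute per fraction standing as target, with starting material at its full charge (a pseudo-first-order constant). It is a reading and carries their scatter.

**Time.** Read from its first and last points, the west run's target falls at 0.205 min⁻¹. I let that fall run on, so by hand teal ends at 2.92% target and a tally of 2.60%, a share of 52.9%.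

**Second substrate.** At 5.00 min, the north-east run at 2.5 equiv reads 10.1% target, more than the west run's 5.4% at 5 equiv. So, between these two runs at 0.50 equiv partner, more second substrate costs end target, and by hand the share with it.

**Feeds.** Ochre's feed takes 40 s, far shorter than 8.0 min, so by hand ochre reads as teal. For violet's slow feed I put the mean fill of starting material at 62.5%, and scaling the tally by that gives me 64.2%. Amber's slow partner should flatten the target curve, so I place it beside violet.

**The forecast.** It names violet, with violet 86% (77% to 92%), ochre 77% (66% to 85%), amber 85% (77% to 91%) and teal 77% (66% to 85%). Of the target's fall it says “It levels near 4–5%”, where my reckoning lets it run on.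

**The result.** Violet comes out highest at 74.3%, then amber 72.5%, ochre 51.4% and teal 48.5%. Teal ends with 2.08% target and 2.21% side product.

    starting material + target → side product (k = 0.0174 L mol⁻¹ s⁻¹)
    starting material + partner ⇌ target (K = 27.8 L mol⁻¹, k = 1.06 L mol⁻¹ s⁻¹)
    second substrate ⇌ dormant form (K = 0.568, k = 0.0678 s⁻¹)
    second substrate + partner ⇌ second product (K = 670 L mol⁻¹, k = 0.120 L mol⁻¹ s⁻¹)

**Why violet gains.** Two steps acting together carry part of the violet-teal gap of 26 percentage points, the undoing of target into starting material + partner and the turning of second substrate + partner into second product. Without the undoing, the gap is 4.4 points. Run over violet's simulated target and starting material, the side tally gives 0.513%, and violet holds 0.537% side product at the end.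

(The runs come from a simulation with made-up constants, and the scatter is random.)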